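## The problem

Compound 14 is an 8-O-4' neolignan: a syringylglycerol chain (C7 on ring A, then C8 and C9) whose C8 oxygen is the phenolic O4' of a sinapyl alcohol unit (ring B). No ring has to be built; the task is an acyclic C7–C8–C9 triol segment that carries an aryl ether at its central carbon. The two adjacent stereocentres, 7S and 8R, stand in the erythro relation. C8 lies next to C7, so a C7 ketone with C8 in place can pass its configuration to C7 through a five-membered chelate between the carbonyl oxygen and O4'; C7 has no comparable handle over C8. The C8–O4' bond joins a secondary carbon to a phenol flanked by two methoxy groups, which is hard to make by substitution at a secondary centre but easy while C8 is still a primary phenacyl carbon. Three features will not survive rough treatment: the free phenol para to the benzylic C7 carbinol (quinone methide formation with acid, base or heat), the cinnamyl alcohol (acid, oxidants, and any hydrogenolysis, which rules out benzyl ethers), and, in every C7 ketone intermediate, the acidic C8–H (epimerisation, retro-aldol, β-elimination of O9). The feature that opens the route is that C9 is an unsubstituted hydroxymethyl group on C8, one carbon at the oxidation level of formaldehyde. The C8–C9 bond can therefore come from formaldehyde and a planar C7=C8 enol ether of an α-aryloxy aryl ketone, and because formaldehyde has no prochiral face, the only stereochemical question in that step is which face of C8 reacts.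

## Retrosynthesis

**14 to 12 (no skeletal bond cut).** The fragile functions of 14 are unveiled last. The O9 silyl ether of 13 is removed by buffered fluoride. The allylic alcohol and the free phenol of 13 are traced to the ethyl cinnamate and the aryl pivalate of 12, both of which fall to one hydride reagent. Carrying the side chain as an ester and the phenol as a pivalate keeps every earlier intermediate free of cinnamyl alcohol and p-hydroxybenzyl alcohol chemistry. The forward step only has to reduce the enoate in the 1,2 sense.

**12 to 10 (C7–H).** The C7 carbinol is traced to the ketone of 11, so that C8 controls C7. The neighbouring cut, C1–C7 by adding a ring A aryl metal to an aldehyde, would put the C8 stereocentre into a far more labile α-aryloxy aldehyde. In 11 the carbonyl oxygen and O4' can hold zinc in a five-membered chelate, and hydride then enters past the C8 hydrogen to give the erythro alcohol. A free O9–H would offer zinc a six-membered chelate with the carbonyl instead, from which hydride delivery opposite the aryloxy group leads to the threo isomer. O9 is therefore silylated first (11 from 10); the bulky silyl ether is a poor donor and leaves the five-membered chelate as the only one available.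

**10 to 8 and 9 (C8–C9, the key cut).** Removing C9 as formaldehyde (9) takes away the only stereocentre of 10 and leaves the achiral Z enol ether 8. The alternatives are less attractive:
- A C7–C8 aldol between an aryloxyacetate enolate and a ring A aldehyde makes two centres at once, but needs an auxiliary for the absolute sense and delivers C9 as an ester that must still be reduced.
- Forming C8–O4' late means substitution at a secondary carbon by a hindered phenol.

The forward reaction must be an enantioface-selective hydroxymethylation of a silyl enol ether by aqueous formaldehyde. This is the province of the Sc(OTf)3/chiral bipyridine diol catalyst, and it needs one enol ether geometry.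

**8 to 6 (O–Si).** Enol ether 8 comes from ketone 6 through its lithium enolate 7. Lithium bridges the enolate oxygen and O4', and strain between ring A and the aryloxy group disfavours the other isomer, so both effects point to the Z geometry. The precursor 6 has no stereochemistry at all.

**6 to 3 and 5 (O4'–C8).** The aryl ether bond is cut while C8 is a primary carbon next to a carbonyl: phenacyl bromide 3 and the phenol of ethyl sinapate 5. This is the most reactive kind of SN2 electrophile and tolerates the hindered phenoxide. Carbenoid O–H insertion of a diazoketone would make the same bond under neutral conditions but costs extra steps, so it is held in reserve.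

**3 to 1, and 5 to 4.** Bromoketone 3 comes from pivalate 2 by α-bromination, and 2 from commercial acetosyringone 1. The pivalate is chosen because it has no α-hydrogen to interfere with enolisation and is cleaved by the same hydride that reduces the ester. Ethyl sinapate 5 is the Fischer ester of commercial sinapic acid 4, which supplies ring B, its E-alkene and all three side-chain carbons.

## Roads not taken

**Alternative 1:** The cut is the O4'–C4' bond, with ring B not yet aromatic. Rh2(OAc)4 would decompose the diazo dione A2, methyl 4-diazo-3,5-dioxocyclohexane-1-carboxylate, and the carbenoid would insert into the free C8 hydroxyl of acetonide A1, the 7,9-acetonide of the ring A erythro triol. The product is the 2-alkoxycyclohexane-1,3-dione A3.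

- Merits: O–H insertion works at a hindered secondary alcohol where substitution by a phenoxide would not. Both stereocentres are already fixed in A1, and no epimerisable α-aryloxy ketone is ever handled. In that respect this road is safer than the chosen one.
- Weak points: A3 is far from ring B. Its dione ring must be dehydrogenated to the aromatic level and O-methylated twice with the benzylic acetonide intact, and the ring ester must then be reduced, reoxidised, olefinated and reduced again to reach the cinnamyl alcohol. A1 must itself be made as a single erythro enantiomer, so the stereochemical problem is moved, not solved, and A2 needs a diazo transfer of its own.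
- Comparison: the chosen plan accepts a configurationally labile ketone (10, 11), but it has ring B aromatic and fully substituted from sinapic acid and makes the ether at a primary carbon in one step. It is shorter by several steps.

**Alternative 2:** The cut is C1–C7. The ring A aryltitanium triisopropoxide A4 would add to the (R)-2-aryloxy-3-silyloxypropanal A5 to give the tris-silyl ether of the target, A6.

- Merits: a non-chelating titanium reagent such as A4 should follow the Felkin–Anh path (aryloxy antiperiplanar to the incoming aryl) and give the erythro relation directly. The endgame from A6 is a single global desilylation, shorter than the four operations that follow the key step of the chosen plan.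
- Weak points: the C8 stereocentre of A5 must come from a chiral building block. Attaching the di-ortho-substituted phenol to it means substitution with inversion at a secondary carbon by a hindered phenol, which is poor. A5 is an α-aryloxy aldehyde, more easily racemised and more prone to β-elimination than ketone 10. Any chelation by the aryloxy oxygen would pull the addition toward threo.
- Comparison: against the shorter endgame, the chosen plan creates C8 catalytically from an achiral ketone that is four simple steps from commercial materials, and sets C7 through a rigid chelate instead of an open transition state.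

**Alternative 3:** The cut is C7–C8. The (E)-γ-aryloxyallyl pinacolboronate A7, which carries ring B as an acetal-protected aldehyde, would add to the silylated syringaldehyde A8 under chiral phosphoric acid catalysis, giving the anti homoallylic alcohol A9 with a vinyl group as latent C9.

- Merits: one catalytic step forms the C7–C8 bond and both stereocentres through a closed chair transition state, and the anti relation follows from the E geometry of A7. No epimerisable intermediate exists, and A8 is a simple silyl ether of a commercial aldehyde. On stereochemical economy this road is better than the chosen one, which needs two stereo-defining steps.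
- Weak points: A7 is not a routine reagent. The E isomer of a γ-aryloxyallylboronate with a bulky 2,6-dimethoxyaryl ether is hard to reach, because metalation of allyl aryl ethers gives the Z series. In A9, C9 arrives one carbon too long and must be cut back by ozonolysis and reduction. Because ozone would also cleave a cinnamyl alkene, ring B must carry a masked aldehyde that is unveiled with acid beside the benzylic alcohol, then olefinated and reduced, about five or six steps after the coupling.
- Comparison: the chosen plan brings C9 in at the right oxidation level from formaldehyde and carries ring B complete from the start, with reagents that are all accessible.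

Key step: step 6

Assumption: the sense of induction of the scandium–bipyridine catalyst is taken to carry over from (Z)-aryl ketone enol ethers, with aryloxy standing where methyl stands. The route is written with the (R,R) ligand as the antipode expected to give 8R; the (S,S) ligand, equally accessible, would replace it should a correlation show the opposite sense.

## Route

Step 1
Reactants: 1 acetosyringone, 1-(4-hydroxy-3,5-dimethoxyphenyl)ethanone
Product: 2 4-acetyl-2,6-dimethoxyphenyl pivalate (2,2-dimethylpropanoate)
Conditions: PivCl, Et3N, DMAP (cat.), CH2Cl2, 0 °C → rt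
Reagents that add atoms: pivaloyl chloride, CC(C)(C)C(=O)Cl
Why: DMAP-catalysed O-acylation of the hindered phenol; the pivalate has no α-hydrogen, so it stays inert in the later enolisation and is removed by i-Bu2AlH in step 9.

Step 2
Reactants: 2 4-acetyl-2,6-dimethoxyphenyl pivalate
Product: 3 4-(2-bromoacetyl)-2,6-dimethoxyphenyl pivalate
Conditions: CuBr2 (2 equiv), EtOAc/CHCl3 1:1, reflux
Reagents that add atoms: CuBr2, Br[Cu]Br
Why: α-bromination of an aryl methyl ketone by CuBr2 through the copper-bound enol, which should brominate the side chain in preference to the ring and stop at the monobromide; the acyl and acyloxy groups further deactivate ring A.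

Step 3
Reactants: 4 sinapic acid, (E)-3-(4-hydroxy-3,5-dimethoxyphenyl)prop-2-enoic acid
Product: 5 ethyl sinapate, ethyl (E)-3-(4-hydroxy-3,5-dimethoxyphenyl)prop-2-enoate
Conditions: EtOH, H2SO4 (cat.), reflux
Reagents that add atoms: ethanol, CCO
Why: Fischer esterification; the E-alkene and the free phenol are untouched.

Step 4
Reactants: 3 4-(2-bromoacetyl)-2,6-dimethoxyphenyl pivalate; 5 ethyl sinapate
Product: 6 ethyl (E)-3-{4-[2-(3,5-dimethoxy-4-pivaloyloxyphenyl)-2-oxoethoxy]-3,5-dimethoxyphenyl}prop-2-enoate
Conditions: K2CO3, acetone, rt → 50 °C
Reagents that add atoms: none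
Why: Williamson ether synthesis: the phenoxide of 5 displaces bromide from the primary phenacyl carbon, a very reactive SN2 electrophile, forming O4'–C8; anhydrous carbonate in acetone should leave the hindered pivalate and the ethyl ester alone.

Step 5
Reactants: 6 ethyl (E)-3-{4-[2-(3,5-dimethoxy-4-pivaloyloxyphenyl)-2-oxoethoxy]-3,5-dimethoxyphenyl}prop-2-enoate
Product: 8 ethyl (E)-3-{4-[(Z)-2-(3,5-dimethoxy-4-pivaloyloxyphenyl)-2-(trimethylsilyloxy)ethenyloxy]-3,5-dimethoxyphenyl}prop-2-enoate, via lithium Z-enolate 7 (not isolated)
Conditions: LiN(SiMe3)2 (1.1 equiv) added to 6 and Me3SiCl (2 equiv), THF, −78 °C; then pentane, filtration, evaporation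
Reagents that add atoms: chlorotrimethylsilane, C[Si](C)(C)Cl; LiN(SiMe3)2, [Li]N([Si](C)(C)C)[Si](C)(C)C (supplies only the lithium of 7)
Why: Kinetic deprotonation of the only acidic C–H (C8) and O-silylation; lithium bridging the enolate oxygen and O4', together with strain between ring A and the aryloxy group in the other isomer, should give the Z geometry, and having Me3SiCl present from the start keeps enolate 7 too short-lived to add to the cinnamate.

Step 6
Reactants: 8 the (Z)-trimethylsilyl enol ether; 9 formaldehyde (37% aqueous solution)
Product: 10 ethyl (E)-3-(4-{[(2R)-1-(3,5-dimethoxy-4-pivaloyloxyphenyl)-3-hydroxy-1-oxopropan-2-yl]oxy}-3,5-dimethoxyphenyl)prop-2-enoate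
Conditions: Sc(OTf)3 (10 mol%), (R,R)-6,6'-bis(1-hydroxy-2,2-dimethylpropyl)-2,2'-bipyridine (12 mol%), aq. HCHO (5 equiv), DME/H2O 9:1, −20 °C
Reagents that add atoms: none
Why: This is a Mukaiyama aldol in aqueous medium: the Sc(OTf)3–bipyridine diol complex (trivalent scandium held by the N2O2 ligand) binds formaldehyde, C8 of enol ether 8 attacks it through an open transition state, and water takes up the silyl group to release β-hydroxy ketone 10 with the new C8–C9 bond. The closest known reaction type is the hydroxymethylation of (Z)-trimethylsilyl enol ethers of propiophenone-type aryl ketones with aqueous formaldehyde under this catalyst; 8 differs in carrying aryloxy where those carry methyl. No ring is closed. The C8 stereocentre is set by the catalyst, whose tert-butyl carbinol arms leave bound formaldehyde open to one enantioface of the enol ether only. Formaldehyde has no prochiral face, so the one selectivity required is enantioface selectivity at C8, and it is secured by the uniform Z geometry of 8 inherited from chelated enolate 7. The cinnamate and the pivalate are inert to this water-tolerant Lewis acid at −20 °C, and the near-neutral medium and low temperature should keep the acidic C8–H of 10 from epimerising; 10 is taken into step 7 without storage.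

Step 7
Reactants: 10 the (2R)-β-hydroxy ketone
Product: 11 ethyl (E)-3-(4-{[(2R)-3-(tert-butyldimethylsilyloxy)-1-(3,5-dimethoxy-4-pivaloyloxyphenyl)-1-oxopropan-2-yl]oxy}-3,5-dimethoxyphenyl)prop-2-enoate
Conditions: TBSCl, imidazole, DMF, 0 °C
Reagents that add atoms: tert-butyldimethylsilyl chloride, CC(C)(C)[Si](C)(C)Cl
Why: Silylation of the primary alcohol with a base too weak to enolise the ketone, so C8 should keep its configuration; the bulky, poorly coordinating silyl ether removes the six-membered O9/C7=O chelate that would steer the next reduction to the threo alcohol.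

Step 8
Reactants: 11 the (2R)-silyloxy ketone
Product: 12 ethyl (E)-3-(4-{[(1S,2R)-3-(tert-butyldimethylsilyloxy)-1-(3,5-dimethoxy-4-pivaloyloxyphenyl)-1-hydroxypropan-2-yl]oxy}-3,5-dimethoxyphenyl)prop-2-enoate (erythro)
Conditions: Zn(BH4)2, Et2O/CH2Cl2, −30 → 0 °C; aq. NH4Cl
Reagents that add atoms: none
Why: Chelation-controlled (Cram chelate) reduction: zinc bridges the C7 carbonyl oxygen and O4' in a five-membered ring, an ortho methoxy group can assist, and hydride enters from the side of the C8 hydrogen, which sets 7S relative to 8R (erythro); Zn(BH4)2 does not touch the enoate or the pivalate at this temperature.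

Step 9
Reactants: 12 the erythro (1S,2R) alcohol
Product: 13 (1S,2R)-3-(tert-butyldimethylsilyloxy)-1-(4-hydroxy-3,5-dimethoxyphenyl)-2-{4-[(E)-3-hydroxyprop-1-enyl]-2,6-dimethoxyphenoxy}propan-1-ol
Conditions: i-Bu2AlH (8 equiv), CH2Cl2, −78 → 0 °C; aq. KNaC4H4O6 (potassium sodium tartrate)
Reagents that add atoms: none
Why: 1,2-Reduction of the cinnamate ester to the allylic alcohol and reductive cleavage of the aryl pivalate by the same reagent, a reduction well established for sinapate esters carrying free phenols; the silyl ether, the E-alkene and both stereocentres are not affected.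

Step 10
Reactants: 13 the O9-silylated triol
Product: 14 (1S,2R)-1-(4-hydroxy-3,5-dimethoxyphenyl)-2-{4-[(E)-3-hydroxyprop-1-enyl]-2,6-dimethoxyphenoxy}propane-1,3-diol (target)
Conditions: Bu4NF, AcOH, THF, 0 °C → rt
Reagents that add atoms: none
Why: Fluoride desilylation of the primary silyl ether; the acetic acid buffer keeps the medium from becoming basic enough to drive the p-hydroxybenzyl alcohol toward a quinone methide, and no stereocentre is touched.

## Compound list

1 | acetosyringone, 1-(4-hydroxy-3,5-dimethoxyphenyl)ethanone | CC(=O)c1cc(OC)c(O)c(OC)c1 | starting material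
2 | 4-acetyl-2,6-dimethoxyphenyl pivalate | CC(=O)c1cc(OC)c(OC(=O)C(C)(C)C)c(OC)c1 | intermediate
3 | 4-(2-bromoacetyl)-2,6-dimethoxyphenyl pivalate | COc1cc(C(=O)CBr)cc(OC)c1OC(=O)C(C)(C)C | intermediate
4 | sinapic acid | COc1cc(/C=C/C(=O)O)cc(OC)c1O | starting material
5 | ethyl sinapate | CCOC(=O)/C=C/c1cc(OC)c(O)c(OC)c1 | intermediate
6 | ethyl (E)-3-{4-[2-(3,5-dimethoxy-4-pivaloyloxyphenyl)-2-oxoethoxy]-3,5-dimethoxyphenyl}prop-2-enoate | COc1cc(C(=O)COc2c(OC)cc(/C=C/C(=O)OCC)cc2OC)cc(OC)c1OC(=O)C(C)(C)C | intermediate
7 | lithium (Z)-enolate of ketone 6 (O–Li cis to the aryloxy oxygen; not isolated) | COc1cc(/C(O[Li])=C/Oc2c(OC)cc(/C=C/C(=O)OCC)cc2OC)cc(OC)c1OC(=O)C(C)(C)C | intermediate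
8 | (Z)-trimethylsilyl enol ether of ketone 6 | COc1cc(/C(O[Si](C)(C)C)=C/Oc2c(OC)cc(/C=C/C(=O)OCC)cc2OC)cc(OC)c1OC(=O)C(C)(C)C | intermediate
9 | formaldehyde (used as 37% aqueous solution) | C=O | starting material
10 | (2R)-α-aryloxy β-hydroxy ketone: ethyl (E)-3-(4-{[(2R)-1-(3,5-dimethoxy-4-pivaloyloxyphenyl)-3-hydroxy-1-oxopropan-2-yl]oxy}-3,5-dimethoxyphenyl)prop-2-enoate | COc1cc(C(=O)[C@@H](CO)Oc2c(OC)cc(/C=C/C(=O)OCC)cc2OC)cc(OC)c1OC(=O)C(C)(C)C | intermediate
11 | O9 tert-butyldimethylsilyl ether of 10, (2R) | COc1cc(C(=O)[C@@H](CO[Si](C)(C)C(C)(C)C)Oc2c(OC)cc(/C=C/C(=O)OCC)cc2OC)cc(OC)c1OC(=O)C(C)(C)C | intermediate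
12 | erythro (1S,2R) alcohol: ethyl (E)-3-(4-{[(1S,2R)-3-(tert-butyldimethylsilyloxy)-1-(3,5-dimethoxy-4-pivaloyloxyphenyl)-1-hydroxypropan-2-yl]oxy}-3,5-dimethoxyphenyl)prop-2-enoate | COc1cc([C@H](O)[C@@H](CO[Si](C)(C)C(C)(C)C)Oc2c(OC)cc(/C=C/C(=O)OCC)cc2OC)cc(OC)c1OC(=O)C(C)(C)C | intermediate
13 | (1S,2R)-3-(tert-butyldimethylsilyloxy)-1-(4-hydroxy-3,5-dimethoxyphenyl)-2-{4-[(E)-3-hydroxyprop-1-enyl]-2,6-dimethoxyphenoxy}propan-1-ol | COc1cc([C@H](O)[C@@H](CO[Si](C)(C)C(C)(C)C)Oc2c(OC)cc(/C=C/CO)cc2OC)cc(OC)c1O | intermediate
14 | (1S,2R)-1-(4-hydroxy-3,5-dimethoxyphenyl)-2-{4-[(E)-3-hydroxyprop-1-enyl]-2,6-dimethoxyphenoxy}propane-1,3-diol | COc1cc([C@H](O)[C@@H](CO)Oc2c(OC)cc(/C=C/CO)cc2OC)cc(OC)c1O | target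

## Step count and risks

Total step count: 10. Longest linear sequence: 9 steps (steps 1, 2 and 4 to 10, from acetosyringone 1); step 3 is a one-step side branch.

**Step 6 (key step).** The most likely failure is eroded enantioface selectivity. The aryloxy oxygen and its ortho methoxy groups may compete with the ligand for scandium, and the aryloxy group is much larger than the methyl group of the established substrates, which may disturb the open transition state. Protodesilylation of 8 back to 6 in the aqueous medium is the second concern, though 6 can be recycled. The fallback gives up asymmetric catalysis for a classical resolution. It sets out from 6: base-mediated aldol with aqueous formaldehyde (K2CO3 cat., 1,4-dioxane, rt) should give the racemic hydroxymethyl ketone F1. Silylation as in step 7 gives the racemic silyl ether F2, and Zn(BH4)2 reduction as in step 8 gives the racemic erythro alcohol F3. Esterification of the C7 hydroxyl with (S)-O-methylmandelic acid (DCC, DMAP) gives the (7S,8R) mandelate F4 and the (7R,8S) mandelate F5, to be separated by chromatography. Treating F4 with i-Bu2AlH as in step 9 cleaves the mandelate along with the ethyl ester and the pivalate, and the route is rejoined at 13.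

**Step 8.** The risk is poor facial selectivity. The hindered aryl ether oxygen may hold zinc only weakly, so that the open Felkin–Anh pathway to the threo alcohol competes; C8 may also epimerise in 11 before hydride arrives. The fallback replaces substrate control by reagent control: Noyori asymmetric transfer hydrogenation of 11 with RuCl(p-cymene)[(R,R)-TsDPEN] in HCO2H/Et3N. This is the catalyst antipode that turns acetophenone into (R)-1-phenylethanol and hence places aryl and hydroxyl as required for 7S here. It sets out from 11 and returns at 12 without any new compound.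

**Step 2.** The risk is loss of chemoselectivity: electrophilic bromination of ring A at C2/C6, each activated by two methoxy groups, or a second bromination of the side chain. The fallback separates enolisation from bromination. It sets out from 2, which is converted with Me3SiOTf/Et3N into the trimethylsilyl enol ether F6; this reacts with N-bromosuccinimide in THF at −78 °C, faster than the arene can, and returns at 3.

**Step 4.** The risk is a sluggish substitution by the di-ortho-substituted, acrylate-deactivated phenoxide, giving time for carbonate-mediated cleavage or transfer of the pivalate and for self-condensation of the bromoketone. The fallback makes the same O4'–C8 bond by carbenoid chemistry under neutral conditions. It sets out from 3, which with N,N'-ditosylhydrazine and DBU should give the diazoketone F7; Rh2(OAc)4-catalysed O–H insertion of F7 into phenol 5 returns at 6.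

## Further compounds

F1 | step 6 | racemic ethyl (E)-3-(4-{[1-(3,5-dimethoxy-4-pivaloyloxyphenyl)-3-hydroxy-1-oxopropan-2-yl]oxy}-3,5-dimethoxyphenyl)prop-2-enoate | COc1cc(C(=O)C(CO)Oc2c(OC)cc(/C=C/C(=O)OCC)cc2OC)cc(OC)c1OC(=O)C(C)(C)C
F2 | step 6 | racemic O9 tert-butyldimethylsilyl ether of F1 | COc1cc(C(=O)C(CO[Si](C)(C)C(C)(C)C)Oc2c(OC)cc(/C=C/C(=O)OCC)cc2OC)cc(OC)c1OC(=O)C(C)(C)C
F3 | step 6 | racemic erythro alcohol, 1:1 mixture of the (1S,2R) and (1R,2S) forms of 12 | COc1cc([C@H](O)[C@@H](CO[Si](C)(C)C(C)(C)C)Oc2c(OC)cc(/C=C/C(=O)OCC)cc2OC)cc(OC)c1OC(=O)C(C)(C)C.COc1cc([C@@H](O)[C@H](CO[Si](C)(C)C(C)(C)C)Oc2c(OC)cc(/C=C/C(=O)OCC)cc2OC)cc(OC)c1OC(=O)C(C)(C)C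
F4 | step 6 | (S)-O-methylmandelate of the (1S,2R) alcohol 12 at the C7 oxygen | COc1cc([C@H](OC(=O)[C@@H](OC)c3ccccc3)[C@@H](CO[Si](C)(C)C(C)(C)C)Oc2c(OC)cc(/C=C/C(=O)OCC)cc2OC)cc(OC)c1OC(=O)C(C)(C)C
F5 | step 6 | (S)-O-methylmandelate of the (1R,2S) enantiomer of 12 at the C7 oxygen | COc1cc([C@@H](OC(=O)[C@@H](OC)c3ccccc3)[C@H](CO[Si](C)(C)C(C)(C)C)Oc2c(OC)cc(/C=C/C(=O)OCC)cc2OC)cc(OC)c1OC(=O)C(C)(C)C
F0 | step 8 | none | none
F6 | step 2 | 2,6-dimethoxy-4-[1-(trimethylsilyloxy)ethenyl]phenyl pivalate | C=C(O[Si](C)(C)C)c1cc(OC)c(OC(=O)C(C)(C)C)c(OC)c1
F7 | step 4 | 4-(2-diazoacetyl)-2,6-dimethoxyphenyl pivalate | COc1cc(C(=O)C=[N+]=[N-])cc(OC)c1OC(=O)C(C)(C)C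
A1 | alternative 1 | 7,9-acetonide of the ring A erythro triol with free C8 hydroxyl and silylated phenol | COc1cc([C@H](OC(C)(C)OC2)[C@@H]2O)cc(OC)c1O[Si](C)(C)C(C)(C)C
A2 | alternative 1 | methyl 4-diazo-3,5-dioxocyclohexane-1-carboxylate | COC(=O)C1CC(=O)C(=[N+]=[N-])C(=O)C1
A3 | alternative 1 | 2-alkoxycyclohexane-1,3-dione from O–H insertion (diketo form) | COc1cc([C@H](OC(C)(C)OC2)[C@@H]2OC3C(=O)CC(C(=O)OC)CC3=O)cc(OC)c1O[Si](C)(C)C(C)(C)C
A4 | alternative 2 | [4-(tert-butyldimethylsilyloxy)-3,5-dimethoxyphenyl]titanium triisopropoxide | COc1cc([Ti](OC(C)C)(OC(C)C)OC(C)C)cc(OC)c1O[Si](C)(C)C(C)(C)C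
A5 | alternative 2 | (R)-2-aryloxy-3-(tert-butyldimethylsilyloxy)propanal carrying the silylated sinapyl alcohol unit | O=C[C@@H](CO[Si](C)(C)C(C)(C)C)Oc1c(OC)cc(/C=C/CO[Si](C)(C)C(C)(C)C)cc1OC
A6 | alternative 2 | tris(tert-butyldimethylsilyl) ether of the target | COc1cc([C@H](O)[C@@H](CO[Si](C)(C)C(C)(C)C)Oc2c(OC)cc(/C=C/CO[Si](C)(C)C(C)(C)C)cc2OC)cc(OC)c1O[Si](C)(C)C(C)(C)C
A7 | alternative 3 | (E)-γ-aryloxyallyl pinacolboronate with ring B as the 5,5-dimethyl-1,3-dioxane acetal | COc1cc(C2OCC(C)(C)CO2)cc(OC)c1O/C=C/CB1OC(C)(C)C(C)(C)O1
A8 | alternative 3 | 4-(tert-butyldimethylsilyloxy)-3,5-dimethoxybenzaldehyde | COc1cc(C=O)cc(OC)c1O[Si](C)(C)C(C)(C)C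
A9 | alternative 3 | anti homoallylic alcohol with vinyl as latent C9 | COc1cc([C@H](O)[C@@H](C=C)Oc2c(OC)cc(C3OCC(C)(C)CO3)cc2OC)cc(OC)c1O[Si](C)(C)C(C)(C)C
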